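## Analysis of the target

Target 25 is a humulane-type sesquiterpenoid acid: an eleven-membered carbocycle fused to an oxirane (a 12-oxabicyclo[9.1.0]dodecene). The ring is numbered here C1 (alkene carbon bearing the carboxyl carbon C15), C2 (alkene CH), C3 (CH–OBz), C4 (CMe2), C5–C7 (CH2), C8 (epoxide carbon with methyl), C9 (epoxide CH), C10 and C11 (CH2, C11 bonded to C1).

There are three stereocentres. C8 and C9 are both R, and the oxirane is trans with respect to the ring bonds (C7 and C10 on opposite faces), so it corresponds to an E-trisubstituted alkene. C3 is R and is separated from the epoxide by at least four ring atoms, so C3 and the epoxide have to be set by two independent events. Across C1=C2 the ring bonds C11 and C3 are cis and the carboxyl group is trans to C3 (E by the sequence rules).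

The sensitive groups are the trisubstituted epoxide (acid, and transannular attack of the C15 carboxyl on C9, which would give a six-membered lactone), the allylic, neopentyl benzoate (hydroxide, ionisation) and the free acid. The difficulty lies in closing a strained medium ring while a trisubstituted enoate of defined geometry, an epoxide and a carbinol next to a quaternary carbon are all put in place.

The strategy rests on one feature. If C3 is a ketone and C1–C2 an alkyne, the segment C3–C2–C1–C15 is a 4-oxo-2-ynoate. Its carbon β to the ketone, C1, is exactly the atom that carries the ring methylene C11, so the C11–C1 bond can be made by adding a C11 radical to that alkyne.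

## Retrosynthetic reasoning

**Acid and benzoate (25 ← 24 ← 23).** The acid is unmasked last from the 2-(trimethylsilyl)ethyl ester 24, because a fluoride-triggered elimination needs neither acid (epoxide) nor hydroxide (benzoate). The C3–O acyl bond is cut next, leading back to allylic alcohol 23. Benzoylation of a hindered but isolated hydroxyl is all the forward step has to achieve.

**C3 stereocentre (23 ← 22).** The C3–H bond is cut, giving the ene keto ester 22. The ketone is wanted anyway as the activating group of the ring closure. A Corey–Bakshi–Shibata reduction then sets C3 by reagent control, and because C8 and C9 are already fixed, any C3 epimer is a separable diastereomer.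

**Ring closure (22 ← 21).** The C11–C1 bond is cut, with removal of the C2 hydrogen, which leads to the open-chain epoxy iodo ynone 21. This bond is chosen because the forward reaction, addition of a nucleophilic primary radical to the β-carbon of an ynone, forms the ring and the trisubstituted enoate in one operation. It does so under neutral conditions, with the epoxide already installed and C15 already at the acid oxidation level. Cutting C2–C3 or C10–C11 instead would force the epoxide or the C3 oxygen to be introduced on the macrocycle.

**Ynone (21 ← 20 ← 15 + 18).** The C2–C3 bond is cut between the neopentyl aldehyde 15 and the propiolate 18, which reacts as its lithium acetylide 19. Aldehyde 15 cannot enolise, so the addition is clean, and a Dess–Martin oxidation of the epimeric carbinol 20 gives 21. Ester 18 comes from propiolic acid 16 and 2-(trimethylsilyl)ethanol 17.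

**Functional-group order on the chain (15 ← 14 ← 13 ← 12).** The aldehyde is traced to alcohol 14 and its 4-methoxybenzyl ether 13. The iodide of 13 is traced to the primary alcohol of epoxy alcohol 12. The iodide has to be made after the epoxidation because alkyl iodides are oxidised by dioxiranes. The ether has to be removable at neutral pH in the presence of epoxide and iodide.

**Epoxide (12 ← 11).** The two C–O bonds of the oxirane are cut, giving the E-homoallylic alcohol 11. A Shi epoxidation on the open chain sets C8 and C9 together under catalyst control, free of any ring-conformation bias.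

**Trisubstituted alkene (11 ← 7 + 8).** The C9–C10 bond and the C8–methyl bond are cut. Syn carboalumination of terminal alkyne 7 gives alkenylalane 9 with the E geometry fixed. Its alanate 10 opens oxirane 8, which supplies C10, C11 and the hydroxyl that later becomes the iodide.

**Quaternary carbon (7 ← 6 ← 5 ← 3 + 2).** The C4–C5 bond is cut between the enolate 4 of methyl isobutyrate 3 and 5-iodopent-1-yne 2, which comes from pent-4-yn-1-ol 1. A single alkylation of a fully substituted enolate builds the gem-dimethyl carbon. Reduction to 6 and protection to 7 bring C3 to the level needed for the carboalumination.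

## Alternatives that were turned down

**Alternative 1: Grob fragmentation of a six–seven fused bicycle.**
- Disconnection and key step: a C3–C8 bond is added in the retrosynthetic sense, so the ring becomes the bicyclic hydroxy mesylate A1 (tertiary C3 alkoxide, C9 mesylate anti to the C3–C8 bond). With a strong amide base, A1 would fragment to the achiral eleven-membered dienone A2, with the C3 ketone, the E C8=C9 alkene and C15 as a silyloxymethyl group.
- For: a fragmentation has no entropic cost and the alkene geometry follows stereospecifically from the relative configuration of A1. On the certainty of ring formation this plan is stronger than the chosen one.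
- Against: A1 has three contiguous fully substituted carbons (C4, C3, C8) and a defined C9 centre, which means a long preparation. A2 is achiral, so both the epoxide and the C3 carbinol would have to be set enantioselectively on the macrocycle, where facial selectivity is governed by the conformers of an E-cycloalkene as much as by the reagent. C15 would still need deprotection and two oxidations with epoxide and benzoate present.
- Comparison: the chosen route accepts a riskier ring closure. In exchange it sets the epoxide on an open chain and carries C15 as an ester throughout.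

**Alternative 2: Nickel allyl–allyl coupling of two allylic bromides.**
- Disconnection and key step: the C10–C11 bond, the central bond of the 1,5-diene C8=C9–C10–C11–C1=C2, is cut. The bis(allylic bromide) A3 would be closed with a zerovalent nickel complex at high dilution to the diene benzoate A4.
- For: the 1,5-diene retron fits exactly, and C3 with its benzoate would be set on an acyclic precursor before ring closure. On that point it is stronger than the chosen route, which sets C3 on the ring.
- Against: allylnickel intermediates interconvert syn and anti forms, so both alkene geometries are at risk. Coupling at the internal termini (C8 or C2) competes. The C3 benzoate is allylic and sits β to the allylnickel terminus C2, so ionisation or elimination to a diene is a structural liability. A4 would still need epoxidation of C8=C9 on the macrocycle with conformational facial control.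
- Comparison: the chosen route closes the ring with the epoxide in place and with no organometallic species next to the C3 oxygen.

**Alternative 3: Cyclobutane unzipping of (−)-caryophyllene oxide.**
- Disconnection and key step: a C2–C5 bond is added in the retrosynthetic sense, which leads to the caryophyllane skeleton. The exocyclic methylene of (−)-caryophyllene oxide A5 would be converted into the tertiary bromo ester A6. With a silane and a thermal initiator, the C1 radical of A6 would cleave the cyclobutane to give the 3-deoxy epoxy enoate A7.
- For: A5 is a cheap, enantiopure terpene that already carries all fifteen carbons, the gem-dimethyl group, the C8 methyl and the (8R,9R)-epoxide. The ring expansion is driven by strain. On step count and on ring formation this is the strongest of the four plans.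
- Against: the cyclobutylcarbinyl radical can also cleave C2–C3. More seriously, A7 has no oxygen at C3. C3 would be an allylic methylene next to a quaternary carbon on an electron-poor alkene. Its oxidation would have to be selective against the other allylic methylene C11, spare the epoxide and set the 3R configuration without any directing group.
- Comparison: the chosen route is longer, but the C3 oxygen is built in from the start as the ketone that activates the ring closure.

Key step: step 13

Assumption (remark on the chemistry): in the oxazaborolidine reduction of step 14 the quaternary C4 flank of the ketone is taken as the larger group and the alkene CH (C2) as the smaller. On that basis the (S)-catalyst is predicted to give the 3R alcohol.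

## Route

**Step 1**
Reactants: 1 pent-4-yn-1-ol
Product: 2 5-iodopent-1-yne
Conditions: I2, PPh3, imidazole, CH2Cl2, 0 °C → rt
Reagents that add atoms: iodine, II
Why: Garegg–Samuelsson (Appel-type) iodination; the alkoxyphosphonium iodide of the primary alcohol is displaced by iodide in an SN2 reaction and the terminal alkyne is inert.

**Step 2**
Reactants: 3 methyl isobutyrate; 2 5-iodopent-1-yne
Product: 5 methyl 2,2-dimethylhept-6-ynoate, via lithium enolate of methyl isobutyrate 4 (not isolated)
Conditions: LDA, THF, −78 °C; then 2, −78 °C → rt
Reagents that add atoms: none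
Why: Ester enolate alkylation; the fully substituted enolate 4 can be alkylated only once and so gives the quaternary C4 directly, and C-alkylation by the primary iodide at low temperature is expected to be faster than proton transfer from the alkyne.

**Step 3**
Reactants: 5 methyl 2,2-dimethylhept-6-ynoate
Product: 6 2,2-dimethylhept-6-yn-1-ol
Conditions: LiAlH4, Et2O, 0 °C → rt
Reagents that add atoms: none
Why: Hydride reduction of the hindered ester to the neopentyl alcohol; an isolated terminal alkyne is not reduced under these conditions.

**Step 4**
Reactants: 6 2,2-dimethylhept-6-yn-1-ol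
Product: 7 1-{[(2,2-dimethylhept-6-yn-1-yl)oxy]methyl}-4-methoxybenzene
Conditions: NaH, 4-methoxybenzyl chloride, Bu4NI (cat.), THF/DMF, 0 °C → rt
Reagents that add atoms: 4-methoxybenzyl chloride, COc1ccc(CCl)cc1
Why: Williamson etherification of the alkoxide; the 4-methoxybenzyl ether is chosen because it survives organoaluminium and alkyllithium reagents and buffered Oxone and can later be removed oxidatively at neutral pH.

**Step 5**
Reactants: 7 1-{[(2,2-dimethylhept-6-yn-1-yl)oxy]methyl}-4-methoxybenzene; 8 oxirane
Product: 11 (E)-9-[(4-methoxybenzyl)oxy]-4,8,8-trimethylnon-3-en-1-ol, via alkenyldimethylalane 9 (not isolated), via lithium alkenylalanate 10 (not isolated)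
Conditions: Me3Al, Cp2ZrCl2 (25 mol%), CH2Cl2, 0 °C → rt; evaporation of excess Me3Al; n-BuLi, hexane, 0 °C; 8, THF, 0 °C → rt; cold 1 M HCl
Reagents that add atoms: trimethylaluminium, C[Al](C)C
Why: Negishi zirconium-catalysed carboalumination adds methyl and aluminium syn across the terminal alkyne with aluminium on the terminal carbon, which fixes the E geometry of C8=C9; the derived alanate transfers its alkenyl group to oxirane with retention and forms the C9–C10 bond.

**Step 6**
Reactants: 11 (E)-9-[(4-methoxybenzyl)oxy]-4,8,8-trimethylnon-3-en-1-ol
Product: 12 2-[(2R,3R)-3-{5-[(4-methoxybenzyl)oxy]-4,4-dimethylpentyl}-3-methyloxiran-2-yl]ethan-1-ol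
Conditions: 1,2:4,5-di-O-isopropylidene-β-D-erythro-2,3-hexodiulo-2,6-pyranose (30 mol%), Oxone (2KHSO5·KHSO4·K2SO4), K2CO3, Bu4NHSO4 (cat.), MeCN/dimethoxymethane/aq. Na2B4O7–Na2EDTA, pH 10.5, 0 °C
Reagents that add atoms: potassium peroxymonosulfate (active part of Oxone), [K+].[O-]S(=O)(=O)OO
Why: Shi asymmetric epoxidation; the chiral dioxirane attacks the E-trisubstituted alkene through a spiro transition state and, by analogy with E-disubstituted and trisubstituted model alkenes, the D-fructose-derived ketone should deliver oxygen to the face that gives the (R,R)-epoxide, setting C8 and C9 together. Hydroxyalkenes and benzylic ethers are tolerated at this pH.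

**Step 7**
Reactants: 12 2-[(2R,3R)-3-{5-[(4-methoxybenzyl)oxy]-4,4-dimethylpentyl}-3-methyloxiran-2-yl]ethan-1-ol
Product: 13 (2R,3R)-3-(2-iodoethyl)-2-{5-[(4-methoxybenzyl)oxy]-4,4-dimethylpentyl}-2-methyloxirane
Conditions: I2, PPh3, imidazole (excess), CH2Cl2, 0 °C
Reagents that add atoms: iodine, II
Why: Garegg–Samuelsson iodination of the primary alcohol by SN2 displacement; imidazole is kept in excess so that the trisubstituted epoxide is not opened, and the iodide is introduced only now because alkyl iodides do not survive dioxiranes.

**Step 8**
Reactants: 13 (2R,3R)-3-(2-iodoethyl)-2-{5-[(4-methoxybenzyl)oxy]-4,4-dimethylpentyl}-2-methyloxirane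
Product: 14 5-[(2R,3R)-3-(2-iodoethyl)-2-methyloxiran-2-yl]-2,2-dimethylpentan-1-ol
Conditions: DDQ, CH2Cl2/pH 7 phosphate buffer, 0 °C → rt
Reagents that add atoms: none
Why: Oxidative cleavage of the 4-methoxybenzyl ether (hydride abstraction from the electron-rich benzylic position, then hydrolysis) at neutral pH, which should leave the epoxide and the alkyl iodide untouched.

**Step 9**
Reactants: 14 5-[(2R,3R)-3-(2-iodoethyl)-2-methyloxiran-2-yl]-2,2-dimethylpentan-1-ol
Product: 15 5-[(2R,3R)-3-(2-iodoethyl)-2-methyloxiran-2-yl]-2,2-dimethylpentanal
Conditions: Dess–Martin periodinane, NaHCO3, CH2Cl2, 0 °C → rt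
Reagents that add atoms: none
Why: Dess–Martin oxidation of the neopentyl alcohol to a non-enolisable aldehyde under buffered, non-nucleophilic conditions compatible with epoxide and iodide.

**Step 10**
Reactants: 16 propiolic acid; 17 2-(trimethylsilyl)ethanol
Product: 18 2-(trimethylsilyl)ethyl propiolate
Conditions: DCC, 4-(dimethylamino)pyridine (5 mol%), CH2Cl2, −20 → 0 °C
Reagents that add atoms: none
Why: Steglich esterification, run cold to limit conjugate addition to the propiolate; the silylethyl ester is chosen because it is cleaved by fluoride without acid or hydroxide.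

**Step 11**
Reactants: 18 2-(trimethylsilyl)ethyl propiolate; 15 5-[(2R,3R)-3-(2-iodoethyl)-2-methyloxiran-2-yl]-2,2-dimethylpentanal
Product: 20 2-(trimethylsilyl)ethyl 4-hydroxy-8-[(2R,3R)-3-(2-iodoethyl)-2-methyloxiran-2-yl]-5,5-dimethyloct-2-ynoate (both C4 epimers), via lithiated silylethyl propiolate 19 (not isolated)
Conditions: LiHMDS, THF, −78 °C; then 15, −78 °C; AcOH, −78 °C
Reagents that add atoms: none
Why: 1,2-Addition of a lithium acetylide to a non-enolisable aldehyde forms the C2–C3 bond; at −78 °C the acetylide should attack neither the primary iodide nor the epoxide, and the new carbinol centre is erased in step 12.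

**Step 12**
Reactants: 20 2-(trimethylsilyl)ethyl 4-hydroxy-8-[(2R,3R)-3-(2-iodoethyl)-2-methyloxiran-2-yl]-5,5-dimethyloct-2-ynoate
Product: 21 2-(trimethylsilyl)ethyl 8-[(2R,3R)-3-(2-iodoethyl)-2-methyloxiran-2-yl]-5,5-dimethyl-4-oxooct-2-ynoate
Conditions: Dess–Martin periodinane, NaHCO3, CH2Cl2, 0 °C
Reagents that add atoms: none
Why: Dess–Martin oxidation of the propargylic alcohol to the 4-oxo-2-ynoate; the ketone has no α-hydrogen on the C4 side, which should make this electrophilic ynone isolable by rapid filtration.

**Step 13**
Reactants: 21 2-(trimethylsilyl)ethyl 8-[(2R,3R)-3-(2-iodoethyl)-2-methyloxiran-2-yl]-5,5-dimethyl-4-oxooct-2-ynoate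
Product: 22 2-(trimethylsilyl)ethyl (1R,4E,11R)-7,7,11-trimethyl-6-oxo-12-oxabicyclo[9.1.0]dodec-4-ene-4-carboxylate
Conditions: (Me3Si)3SiH (1.3 equiv, syringe pump), Et3B (0.3 equiv in portions), air, PhH (2 mM), 25 °C
Reagents that add atoms: none
Why: The silyl radical formed on Et3B/O2 initiation abstracts iodine from 21 to give the nucleophilic primary C11 radical, which adds to C1 of the doubly activated alkyne; the α-keto vinyl radical at C2 then takes hydrogen from the silane and regenerates the silyl radical. The closest known reaction type is the silane- or stannane-mediated endo macrocyclisation of ω-iodoalkyl enones and ynones at high dilution. The ring closes in the 11-endo-dig mode, with both alkyne carbons ending in the ring. No stereocentre is formed; the alkene geometry is decided when the linear vinyl radical takes up hydrogen, which should arrive from the outer side of the ring, cis to the ester, so that C3 ends cis to C11. This is also the fumarate-like arrangement to which reversible silyl-radical addition can equilibrate a minor isomer. The step needs attack at C1 and not at C2: C1 is β to the ketone, the stronger acceptor, attack there gives the conjugated α-keto vinyl radical, and C2 is shielded by the quaternary C4 and would need the smaller exo ring. Cyclisation must also outrun reduction of the C11 radical, which is why the silane, a slower hydrogen donor than a stannane, is kept at millimolar concentration, while iodine abstraction stays fast enough to outpace silyl-radical addition to the ynone. The epoxide should survive because the radical centre is two carbons away from it and no oxiranylcarbinyl radical is formed.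

**Step 14**
Reactants: 22 2-(trimethylsilyl)ethyl (1R,4E,11R)-7,7,11-trimethyl-6-oxo-12-oxabicyclo[9.1.0]dodec-4-ene-4-carboxylate
Product: 23 2-(trimethylsilyl)ethyl (1R,4E,6R,11R)-6-hydroxy-7,7,11-trimethyl-12-oxabicyclo[9.1.0]dodec-4-ene-4-carboxylate
Conditions: (S)-1-methyl-3,3-diphenyltetrahydro-1H,3H-pyrrolo[1,2-c][1,3,2]oxazaborole (0.5–1.0 equiv), BH3·SMe2, THF, −30 °C; MeOH
Reagents that add atoms: none
Why: Corey–Bakshi–Shibata reduction; the ketone should bind the catalyst boron through the lone pair on the side of the small alkene CH and away from the quaternary C4, and intramolecular hydride delivery then gives the 3R carbinol in the same sense as acetophenone gives (R)-1-phenylethanol with the (S)-catalyst. The catalysed 1,2-reduction is expected to be faster than any reaction of the borane with the enoate or epoxide, and a C3 epimer would be a separable diastereomer.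

**Step 15**
Reactants: 23 2-(trimethylsilyl)ethyl (1R,4E,6R,11R)-6-hydroxy-7,7,11-trimethyl-12-oxabicyclo[9.1.0]dodec-4-ene-4-carboxylate
Product: 24 2-(trimethylsilyl)ethyl (1R,4E,6R,11R)-6-(benzoyloxy)-7,7,11-trimethyl-12-oxabicyclo[9.1.0]dodec-4-ene-4-carboxylate
Conditions: BzCl, Et3N, 4-(dimethylamino)pyridine (20 mol%), CH2Cl2, 0 °C → rt
Reagents that add atoms: benzoyl chloride, O=C(Cl)c1ccccc1
Why: Nucleophile-catalysed acylation through the N-benzoylpyridinium ion, which should be reactive enough for the hindered carbinol; the C–O bond is not touched, so the C3 configuration is retained, and the conditions are basic and non-aqueous.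

**Step 16**
Reactants: 24 2-(trimethylsilyl)ethyl (1R,4E,6R,11R)-6-(benzoyloxy)-7,7,11-trimethyl-12-oxabicyclo[9.1.0]dodec-4-ene-4-carboxylate
Product: 25 (1R,4E,6R,11R)-6-(benzoyloxy)-7,7,11-trimethyl-12-oxabicyclo[9.1.0]dodec-4-ene-4-carboxylic acid
Conditions: tris(dimethylamino)sulfonium difluorotrimethylsilicate, [(Me2N)3S][Me3SiF2], DMF, 0 °C → rt; AcOH; extraction from pH 5 buffer
Reagents that add atoms: none
Why: Fluoride attacks silicon and triggers β-elimination of ethene and fluorotrimethylsilane, releasing the carboxylate without hydrolysis; an anhydrous, weakly basic fluoride source is chosen to spare the benzoate, and the mild acidification avoids acid-promoted lactonisation onto the epoxide.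

## Compound list

1 | pent-4-yn-1-ol | C#CCCCO | starting material
2 | 5-iodopent-1-yne | C#CCCCI | intermediate
3 | methyl isobutyrate | COC(=O)C(C)C | starting material
4 | lithium enolate of methyl isobutyrate | [Li+].[O-]C(OC)=C(C)C | intermediate
5 | methyl 2,2-dimethylhept-6-ynoate | C#CCCCC(C)(C)C(=O)OC | intermediate
6 | 2,2-dimethylhept-6-yn-1-ol | C#CCCCC(C)(C)CO | intermediate
7 | 1-{[(2,2-dimethylhept-6-yn-1-yl)oxy]methyl}-4-methoxybenzene | C#CCCCC(C)(C)COCc1ccc(OC)cc1 | intermediate
8 | oxirane | C1CO1 | starting material
9 | (E)-{7-[(4-methoxybenzyl)oxy]-2,6,6-trimethylhept-1-en-1-yl}dimethylalane | C[Al](C)/C=C(\C)CCCC(C)(C)COCc1ccc(OC)cc1 | intermediate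
10 | lithium butyl{(E)-7-[(4-methoxybenzyl)oxy]-2,6,6-trimethylhept-1-en-1-yl}dimethylalanate | [Li+].CCCC[Al-](C)(C)/C=C(\C)CCCC(C)(C)COCc1ccc(OC)cc1 | intermediate
11 | (E)-9-[(4-methoxybenzyl)oxy]-4,8,8-trimethylnon-3-en-1-ol | OCC/C=C(\C)CCCC(C)(C)COCc1ccc(OC)cc1 | intermediate
12 | 2-[(2R,3R)-3-{5-[(4-methoxybenzyl)oxy]-4,4-dimethylpentyl}-3-methyloxiran-2-yl]ethan-1-ol | OCC[C@H]1O[C@]1(C)CCCC(C)(C)COCc1ccc(OC)cc1 | intermediate
13 | (2R,3R)-3-(2-iodoethyl)-2-{5-[(4-methoxybenzyl)oxy]-4,4-dimethylpentyl}-2-methyloxirane | ICC[C@H]1O[C@]1(C)CCCC(C)(C)COCc1ccc(OC)cc1 | intermediate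
14 | 5-[(2R,3R)-3-(2-iodoethyl)-2-methyloxiran-2-yl]-2,2-dimethylpentan-1-ol | ICC[C@H]1O[C@]1(C)CCCC(C)(C)CO | intermediate
15 | 5-[(2R,3R)-3-(2-iodoethyl)-2-methyloxiran-2-yl]-2,2-dimethylpentanal | ICC[C@H]1O[C@]1(C)CCCC(C)(C)C=O | intermediate
16 | propiolic acid | C#CC(=O)O | starting material
17 | 2-(trimethylsilyl)ethanol | C[Si](C)(C)CCO | starting material
18 | 2-(trimethylsilyl)ethyl propiolate | C#CC(=O)OCC[Si](C)(C)C | intermediate
19 | 2-(trimethylsilyl)ethyl 3-lithiopropiolate | [Li]C#CC(=O)OCC[Si](C)(C)C | intermediate
20 | 2-(trimethylsilyl)ethyl 4-hydroxy-8-[(2R,3R)-3-(2-iodoethyl)-2-methyloxiran-2-yl]-5,5-dimethyloct-2-ynoate (both C4 epimers) | ICC[C@H]1O[C@]1(C)CCCC(C)(C)C(O)C#CC(=O)OCC[Si](C)(C)C | intermediate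
21 | 2-(trimethylsilyl)ethyl 8-[(2R,3R)-3-(2-iodoethyl)-2-methyloxiran-2-yl]-5,5-dimethyl-4-oxooct-2-ynoate | ICC[C@H]1O[C@]1(C)CCCC(C)(C)C(=O)C#CC(=O)OCC[Si](C)(C)C | intermediate
22 | 2-(trimethylsilyl)ethyl (1R,4E,11R)-7,7,11-trimethyl-6-oxo-12-oxabicyclo[9.1.0]dodec-4-ene-4-carboxylate | CC1(C)CCC[C@@]2(C)O[C@@H]2CC/C(C(=O)OCC[Si](C)(C)C)=C\C1=O | intermediate
23 | 2-(trimethylsilyl)ethyl (1R,4E,6R,11R)-6-hydroxy-7,7,11-trimethyl-12-oxabicyclo[9.1.0]dodec-4-ene-4-carboxylate | CC1(C)CCC[C@@]2(C)O[C@@H]2CC/C(C(=O)OCC[Si](C)(C)C)=C\[C@H]1O | intermediate
24 | 2-(trimethylsilyl)ethyl (1R,4E,6R,11R)-6-(benzoyloxy)-7,7,11-trimethyl-12-oxabicyclo[9.1.0]dodec-4-ene-4-carboxylate | CC1(C)CCC[C@@]2(C)O[C@@H]2CC/C(C(=O)OCC[Si](C)(C)C)=C\[C@H]1OC(=O)c1ccccc1 | intermediate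
25 | (1R,4E,6R,11R)-6-(benzoyloxy)-7,7,11-trimethyl-12-oxabicyclo[9.1.0]dodec-4-ene-4-carboxylic acid | CC1(C)CCC[C@@]2(C)O[C@@H]2CC/C(C(=O)O)=C\[C@H]1OC(=O)c1ccccc1 | target

## Step count and least certain steps

Total step count: 16. Longest linear sequence: 15 steps (steps 1–9 and 11–16, from pent-4-yn-1-ol 1); step 10 is a one-step side branch.

**Step 13 (key step).** The most likely failure is reduction of the C11 radical before ring closure, because closing an eleven-membered ring is slow and the silane is always present. Further risks are:
- addition of the silyl radical to the ynone in place of iodine abstraction;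
- attack at C2, which would give the ten-membered exo ring;
- a 1,5-hydrogen shift from the C8 methyl group to C11, after which the epoxide would open;
- hydrogen uptake on the inner side, which would give the other alkene geometry. An added thiyl-radical equilibration (catalytic PhSSPh, light) would be the remedy for this last point.

Fallback: the more reactive alkene acceptor would be used and the double bond restored afterwards. Propargylic alcohol 20 would be reduced with NaAlH2(OCH2CH2OMe)2 at −72 °C (hydroxyl-directed trans-hydroalumination) to 2-(trimethylsilyl)ethyl (E)-4-hydroxy-8-[(2R,3R)-3-(2-iodoethyl)-2-methyloxiran-2-yl]-5,5-dimethyloct-2-enoate F1. Dess–Martin oxidation would give the (E)-4-oxo-2-enoate F2. Cyclisation with (Me3Si)3SiH and Et3B/air at high dilution, now an 11-endo-trig closure, would give the saturated eleven-membered keto ester F3. This would be converted with LiHMDS and Me3SiCl into the trimethylsilyl enol ether F4, which can form only towards C2. Saegusa–Ito dehydrogenation with Pd(OAc)2 in MeCN would bring the sequence back to 22.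

**Step 14.** Poor or reversed facial selectivity is the main risk. The size ranking of the two ketone flanks (quaternary C4 against the alkene CH) is an assumption, and the conformation of the ring may impose its own bias; conjugate reduction of the ene keto ester is a lesser risk.

Fallback: substrate control with separation and recycling. Ketone 22 would be reduced under Luche conditions (NaBH4, CeCl3·7H2O, MeOH, −78 °C). The 3R alcohol 23 would be separated by chromatography from 2-(trimethylsilyl)ethyl (1R,4E,6S,11R)-6-hydroxy-7,7,11-trimethyl-12-oxabicyclo[9.1.0]dodec-4-ene-4-carboxylate F5, and F5 would be oxidised with Dess–Martin periodinane back to 22 and resubmitted. The sequence rejoins the route at 23.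

**Step 7.** The 3,4-epoxy alcohol 12 may cyclise through its own hydroxyl onto the tertiary epoxide carbon (a 5-endo opening to a tetrahydrofuranol), or the epoxide may be opened by the phosphonium iodide reagent, if traces of acid appear.

Fallback: the hydroxyl would be turned into a leaving group before the epoxide exists. Alcohol 11 would be converted with TsCl and pyridine into (E)-9-[(4-methoxybenzyl)oxy]-4,8,8-trimethylnon-3-en-1-yl 4-methylbenzenesulfonate F6. Shi epoxidation under the conditions of step 6 would give the (R,R)-epoxy tosylate F7. Finkelstein exchange (NaI, NaHCO3, acetone) would give iodide 13.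

**Step 5.** Incomplete formation of the alanate, or transfer of butyl or methyl in place of the alkenyl group to oxirane, would lower the conversion. Coordination of Me3Al to the benzylic ether could also cause loss of the protecting group.

Fallback: the alkenyl metal would be isolated as a halide. Alkyne 7 would be carboaluminated as before and quenched with I2 to give (E)-1-iodo-7-[(4-methoxybenzyl)oxy]-2,6,6-trimethylhept-1-ene F8. Iodine–lithium exchange with t-BuLi in Et2O at −78 °C and addition of the alkenyllithium to oxirane 8 would return to 11.

**Step 16.** The fluoride source is basic enough that loss or migration of the benzoate, deprotonation at the allylic C3–H or attack of the freed carboxylate on the epoxide may compete with the desired elimination.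

Fallback: the order of the last two steps would be exchanged so that no benzoate is present during the fluoride step. Alcohol 23 would be treated with the same fluoride reagent to give (1R,4E,6R,11R)-6-hydroxy-7,7,11-trimethyl-12-oxabicyclo[9.1.0]dodec-4-ene-4-carboxylic acid F9. Lactonisation is excluded here because the hydroxyl and the carboxyl are trans across the alkene. Excess BzCl in pyridine would give the benzoate mixed benzoic anhydride F10, and aqueous pyridine would hydrolyse the anhydride to give target 25.

## Further compounds

F1 | step 13 | 2-(trimethylsilyl)ethyl (E)-4-hydroxy-8-[(2R,3R)-3-(2-iodoethyl)-2-methyloxiran-2-yl]-5,5-dimethyloct-2-enoate (both C4 epimers) | ICC[C@H]1O[C@]1(C)CCCC(C)(C)C(O)/C=C/C(=O)OCC[Si](C)(C)C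
F2 | step 13 | 2-(trimethylsilyl)ethyl (E)-8-[(2R,3R)-3-(2-iodoethyl)-2-methyloxiran-2-yl]-5,5-dimethyl-4-oxooct-2-enoate | ICC[C@H]1O[C@]1(C)CCCC(C)(C)C(=O)/C=C/C(=O)OCC[Si](C)(C)C
F3 | step 13 | 2-(trimethylsilyl)ethyl (1R,11R)-7,7,11-trimethyl-6-oxo-12-oxabicyclo[9.1.0]dodecane-4-carboxylate (both C4 epimers) | CC1(C)CCC[C@@]2(C)O[C@@H]2CCC(C(=O)OCC[Si](C)(C)C)CC1=O
F4 | step 13 | 2-(trimethylsilyl)ethyl (1R,11R)-7,7,11-trimethyl-6-[(trimethylsilyl)oxy]-12-oxabicyclo[9.1.0]dodec-5-ene-4-carboxylate | CC1(C)CCC[C@@]2(C)O[C@@H]2CCC(C(=O)OCC[Si](C)(C)C)C=C1O[Si](C)(C)C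
F5 | step 14 | 2-(trimethylsilyl)ethyl (1R,4E,6S,11R)-6-hydroxy-7,7,11-trimethyl-12-oxabicyclo[9.1.0]dodec-4-ene-4-carboxylate | CC1(C)CCC[C@@]2(C)O[C@@H]2CC/C(C(=O)OCC[Si](C)(C)C)=C\[C@@H]1O
F6 | step 7 | (E)-9-[(4-methoxybenzyl)oxy]-4,8,8-trimethylnon-3-en-1-yl 4-methylbenzenesulfonate | Cc1ccc(cc1)S(=O)(=O)OCC/C=C(\C)CCCC(C)(C)COCc1ccc(OC)cc1
F7 | step 7 | 2-[(2R,3R)-3-{5-[(4-methoxybenzyl)oxy]-4,4-dimethylpentyl}-3-methyloxiran-2-yl]ethyl 4-methylbenzenesulfonate | Cc1ccc(cc1)S(=O)(=O)OCC[C@H]1O[C@]1(C)CCCC(C)(C)COCc1ccc(OC)cc1
F8 | step 5 | (E)-1-iodo-7-[(4-methoxybenzyl)oxy]-2,6,6-trimethylhept-1-ene | I/C=C(\C)CCCC(C)(C)COCc1ccc(OC)cc1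
F9 | step 16 | (1R,4E,6R,11R)-6-hydroxy-7,7,11-trimethyl-12-oxabicyclo[9.1.0]dodec-4-ene-4-carboxylic acid | CC1(C)CCC[C@@]2(C)O[C@@H]2CC/C(C(=O)O)=C\[C@H]1O
F10 | step 16 | benzoic (1R,4E,6R,11R)-6-(benzoyloxy)-7,7,11-trimethyl-12-oxabicyclo[9.1.0]dodec-4-ene-4-carboxylic anhydride | CC1(C)CCC[C@@]2(C)O[C@@H]2CC/C(C(=O)OC(=O)c3ccccc3)=C\[C@H]1OC(=O)c1ccccc1
A1 | alternative 1 | six–seven fused bicyclic hydroxy mesylate (racemic, relative configuration: trans ring fusion, C8 methyl cis to C9 mesylate) | CC1(C)CCC[C@]2(C)[C@@H](OS(C)(=O)=O)CCC(CO[Si](C)(C)C(C)(C)C)=C[C@@]12O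
A2 | alternative 1 | achiral eleven-membered dienone with C15 as tert-butyldimethylsilyl ether | CC1(C)CCC/C(C)=C/CC/C(CO[Si](C)(C)C(C)(C)C)=C\C1=O
A3 | alternative 2 | open-chain bis(allylic bromide) with the (R)-benzoate at C3, silylethyl ester | BrC/C=C(\C)CCCC(C)(C)[C@H](OC(=O)c1ccccc1)/C=C(\CBr)C(=O)OCC[Si](C)(C)C
A4 | alternative 2 | eleven-membered diene benzoate, silylethyl ester | CC1(C)CCC/C(C)=C/CC/C(C(=O)OCC[Si](C)(C)C)=C\[C@H]1OC(=O)c1ccccc1
A5 | alternative 3 | (−)-caryophyllene oxide | C=C1CC[C@H]2O[C@]2(C)CC[C@@H]3[C@@H]1CC3(C)C
A6 | alternative 3 | tertiary bromo methyl ester from caryophyllene oxide (Br and CO2Me on C1, both C1 epimers) | COC(=O)C1(Br)CC[C@H]2O[C@]2(C)CC[C@@H]3[C@@H]1CC3(C)C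
A7 | alternative 3 | 3-deoxy epoxy enoate macrocycle, methyl ester | CC1(C)CCC[C@@]2(C)O[C@@H]2CC/C(C(=O)OC)=C\C1
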